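**Plan**
- Retrosynthesis removes the C4 O-methyl and then cuts N1–C2 and N1–C6 of the pyridine. The pyridine carries oxygen on C4 and the carboxyl on C2 (the chelidamic acid pattern), so C2 and C6 are the 1,5-related carbonyl carbons of a 5-methoxy-2,4,6-trioxohexanoate and N1 can be inserted last from ammonia.
- The open chain is cut at C5–C6 (Claisen acylation by a thiazole-4-carboxylate) and at C2–C3 (oxalylation of methoxyacetone). Thiazole C2–CH2 is cut to a B-alkyl Suzuki pair, and the side chain C3–C4 to an epoxide plus a Grignard reagent.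
- Forward: side chain (steps 1–2), coupling to the purchased thiazole ring (step 3), diketo ester (step 4), triketo ester (step 5), closure of the pyridine ring, the only ring made (step 6), then O-methylation, desilylation and saponification (steps 7–9).
- Stereochemistry: the single (S) carbinol centre is bought as (S)-propylene oxide. The Grignard reagent attacks the CH2 terminus, the C–O bond at the stereocentre is never broken, and the centre travels as its TBS ether until step 8.

Key step: step 6

Remark: compounds 12 and 14 are drawn as single tautomers (chelated C5–C6 enol; NH-4-pyridone). Each is expected to be a tautomeric mixture, which does not affect the following step.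

**Step 1**
Reactants: 1 (S)-propylene oxide; 2 but-3-en-1-ylmagnesium bromide
Product: 3 (2S)-hept-6-en-2-ol
Conditions: CuI (10 mol%), THF, −30 °C → 0 °C; aq. NH4Cl
Reagents that add atoms: none
Why: Copper-catalysed Grignard opening of a terminal epoxide proceeds by SN2 attack at the unsubstituted CH2, so the secondary alcohol should form with the stereocentre of 1 carried over unchanged because its C–O bond is not involved.

**Step 2**
Reactants: 3 (2S)-hept-6-en-2-ol
Product: 4 tert-butyl{[(2S)-hept-6-en-2-yl]oxy}dimethylsilane
Conditions: TBSCl, imidazole, DMF, rt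
Reagents that add atoms: tert-butyldimethylsilyl chloride, CC(C)(C)[Si](C)(C)Cl
Why: Standard silylation of a secondary alcohol (silyl ether protection) masks the hydroxyl against the organoborane, the amide base and the enolates of steps 3 and 5.

**Step 3**
Reactants: 4 tert-butyl{[(2S)-hept-6-en-2-yl]oxy}dimethylsilane; 5 ethyl 2-bromo-1,3-thiazole-4-carboxylate
Product: 7 ethyl 2-[(6S)-6-{[tert-butyl(dimethyl)silyl]oxy}heptyl]-1,3-thiazole-4-carboxylate, via B-alkyl-9-BBN adduct 6 (not isolated)
Conditions: 9-BBN (9-borabicyclo[3.3.1]nonane), THF, 0 °C → rt; then 5, PdCl2(dppf) (5 mol%; dppf = 1,1'-bis(diphenylphosphino)ferrocene), aq. K3PO4, DMF, 50 °C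
Reagents that add atoms: none
Why: Anti-Markovnikov hydroboration of the terminal alkene followed by B-alkyl Suzuki–Miyaura coupling at the activated C2–Br bond of the thiazole (oxidative addition of zerovalent palladium, with the wide-bite-angle dppf ligand disfavouring β-hydride elimination) should join the chain to the heterocycle without touching the ester or the silyl ether.

**Step 4**
Reactants: 8 methoxyacetone; 9 diethyl oxalate
Product: 10 ethyl 5-methoxy-2,4-dioxopentanoate
Conditions: NaOEt, EtOH, 0 °C → rt; then cold aq. HCl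
Reagents that add atoms: none
Why: Crossed Claisen condensation in which the non-enolisable oxalate acylates the ketone at its methyl group under equilibrating alkoxide conditions, the product being drained from the equilibrium as its stabilised sodium enolate.

**Step 5**
Reactants: 10 ethyl 5-methoxy-2,4-dioxopentanoate; 7 ethyl 2-[(6S)-6-{[tert-butyl(dimethyl)silyl]oxy}heptyl]-1,3-thiazole-4-carboxylate
Product: 12 ethyl 6-{2-[(6S)-6-{[tert-butyl(dimethyl)silyl]oxy}heptyl]-1,3-thiazol-4-yl}-5-methoxy-2,4,6-trioxohexanoate (drawn as the C5–C6 enol with the C6 hydroxyl cis to the C4 carbonyl), via dilithium dianion 11 (not isolated)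
Conditions: 10 (2.2 equiv.), LiN(iPr)2 (4.4 equiv.), THF, −78 → −20 °C; then 7 (1 equiv.), −78 → 0 °C; aq. NH4Cl
Reagents that add atoms: none
Why: This is the γ-acylation of a 1,3-dicarbonyl dianion by an ester (dianion Claisen condensation): with C3 already an enolate, the second deprotonation can only take place at the methoxymethyl carbon C5, whose carbanion is the more reactive site and should add to the electron-poor heteroaryl ester, the excess dianion serving to deprotonate the more acidic product.

**Step 6**
Reactants: 12 ethyl 6-{2-[(6S)-6-{[tert-butyl(dimethyl)silyl]oxy}heptyl]-1,3-thiazol-4-yl}-5-methoxy-2,4,6-trioxohexanoate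
Product: 14 ethyl 6-{2-[(6S)-6-{[tert-butyl(dimethyl)silyl]oxy}heptyl]-1,3-thiazol-4-yl}-5-methoxy-4-oxo-1,4-dihydropyridine-2-carboxylate, via C2 enaminone 13 (not isolated)
Conditions: NH4OAc (10 equiv.), EtOH, 75 °C
Reagents that add atoms: ammonium acetate, CC(=O)[O-].[NH4+]
Why: Ammonia released from the acetate buffer should add to the most electrophilic carbonyl, the C2 keto group next to the ester, and lose water to give enaminone 13, whose nitrogen then adds to the C6 thiazolyl ketone; a second dehydration gives the 4-pyridone. The closest known reaction type is the conversion of 1,3,5-tricarbonyl compounds and 4-pyranones into 4-pyridones by ammonia, as in the chelidonic to chelidamic acid series. The one ring closes by 6-exo-trig attack of the enamine nitrogen on the C6 carbonyl followed by elimination of water; if the chain cyclises first to the 4-pyranone, ammonia should open it by conjugate addition and reclose to the same pyridone. No stereocentre is formed, and the remote (S)-silyloxy centre is not involved. The step needs nitrogen to bridge C2 and C6 and to leave C4 alone: only the 1,5-related pair C2/C6 can give a six-membered aromatic-type ring, whereas C4 is a vinylogous acid carbonyl from both sides, the least electrophilic of the three, and the methoxy-bearing C5 is never electrophilic. The buffered ammonia source in ethanol, the alcohol of the ester, is chosen to spare the ethyl ester and the silyl ether.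

**Step 7**
Reactants: 14 ethyl 6-{2-[(6S)-6-{[tert-butyl(dimethyl)silyl]oxy}heptyl]-1,3-thiazol-4-yl}-5-methoxy-4-oxo-1,4-dihydropyridine-2-carboxylate
Product: 15 ethyl 6-{2-[(6S)-6-{[tert-butyl(dimethyl)silyl]oxy}heptyl]-1,3-thiazol-4-yl}-4,5-dimethoxypyridine-2-carboxylate
Conditions: MeI, Ag2CO3, toluene, 50 °C, dark
Reagents that add atoms: iodomethane, CI
Why: Silver-assisted O-alkylation of the ambident pyridone (SN2 on iodomethane) should occur at oxygen because the ring nitrogen is flanked by the ester and the thiazolyl group and the silver salt in a non-polar solvent favours the oxygen terminus, as in the O-alkylation of chelidamate esters.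

**Step 8**
Reactants: 15 ethyl 6-{2-[(6S)-6-{[tert-butyl(dimethyl)silyl]oxy}heptyl]-1,3-thiazol-4-yl}-4,5-dimethoxypyridine-2-carboxylate
Product: 16 ethyl 6-{2-[(6S)-6-hydroxyheptyl]-1,3-thiazol-4-yl}-4,5-dimethoxypyridine-2-carboxylate
Conditions: HCl (1.25 M in EtOH), EtOH, 0 °C → rt; aq. NaHCO3
Reagents that add atoms: none
Why: Acid-catalysed solvolysis of a secondary TBS ether (silyl ether cleavage) leaves the C–O bond of the stereocentre intact, and ethanol as solvent makes any transesterification of the ethyl ester degenerate.

**Step 9**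
Reactants: 16 ethyl 6-{2-[(6S)-6-hydroxyheptyl]-1,3-thiazol-4-yl}-4,5-dimethoxypyridine-2-carboxylate
Product: 17 6-{2-[(6S)-6-hydroxyheptyl]-1,3-thiazol-4-yl}-4,5-dimethoxypyridine-2-carboxylic acid
Conditions: LiOH, THF/H2O, 0 °C → rt; then aq. HCl to pH 3–4
Reagents that add atoms: lithium hydroxide, [Li+].[OH-]
Why: Saponification of the picolinate-type ethyl ester (acyl–oxygen cleavage) followed by acidification to the isoelectric range should release the acid, since nothing else in the molecule is base-labile at room temperature and the carbinol centre cannot epimerise.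

**Compound list**
1 | (S)-propylene oxide [(2S)-2-methyloxirane] | C[C@H]1CO1 | starting material
2 | but-3-en-1-ylmagnesium bromide | C=CCC[Mg]Br | starting material
3 | (2S)-hept-6-en-2-ol | C=CCCC[C@H](C)O | intermediate
4 | tert-butyl{[(2S)-hept-6-en-2-yl]oxy}dimethylsilane | C=CCCC[C@H](C)O[Si](C)(C)C(C)(C)C | intermediate
5 | ethyl 2-bromo-1,3-thiazole-4-carboxylate | CCOC(=O)c1csc(Br)n1 | starting material
6 | 9-[(6S)-6-{[tert-butyl(dimethyl)silyl]oxy}heptyl]-9-borabicyclo[3.3.1]nonane | B1(C2CCCC1CCC2)CCCCC[C@H](C)O[Si](C)(C)C(C)(C)C | intermediate (not isolated)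
7 | ethyl 2-[(6S)-6-{[tert-butyl(dimethyl)silyl]oxy}heptyl]-1,3-thiazole-4-carboxylate | CCOC(=O)c1csc(CCCCC[C@H](C)O[Si](C)(C)C(C)(C)C)n1 | intermediate
8 | methoxyacetone (1-methoxypropan-2-one) | COCC(C)=O | starting material
9 | diethyl oxalate | CCOC(=O)C(=O)OCC | starting material
10 | ethyl 5-methoxy-2,4-dioxopentanoate | CCOC(=O)C(=O)CC(=O)COC | intermediate
11 | dilithium dianion of 10 (deprotonated at C3 and C5; dilithium 1-ethoxy-5-methoxy-1-oxopenta-2,4-diene-2,4-diolate) | [Li+].[Li+].CCOC(=O)C([O-])=CC([O-])=COC | intermediate (not isolated)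
12 | ethyl 6-{2-[(6S)-6-{[tert-butyl(dimethyl)silyl]oxy}heptyl]-1,3-thiazol-4-yl}-5-methoxy-2,4,6-trioxohexanoate, chelated C5–C6 enol | CCOC(=O)C(=O)CC(=O)/C(OC)=C(\O)c1csc(CCCCC[C@H](C)O[Si](C)(C)C(C)(C)C)n1 | intermediate
13 | ethyl 2-amino-6-{2-[(6S)-6-{[tert-butyl(dimethyl)silyl]oxy}heptyl]-1,3-thiazol-4-yl}-6-hydroxy-5-methoxy-4-oxohexa-2,5-dienoate (C2 enaminone, NH2 cis to the C4 carbonyl) | N/C(C(=O)OCC)=C\C(=O)/C(OC)=C(\O)c1csc(CCCCC[C@H](C)O[Si](C)(C)C(C)(C)C)n1 | intermediate (not isolated)
14 | ethyl 6-{2-[(6S)-6-{[tert-butyl(dimethyl)silyl]oxy}heptyl]-1,3-thiazol-4-yl}-5-methoxy-4-oxo-1,4-dihydropyridine-2-carboxylate | CCOC(=O)c1cc(=O)c(OC)c(-c2csc(CCCCC[C@H](C)O[Si](C)(C)C(C)(C)C)n2)[nH]1 | intermediate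
15 | ethyl 6-{2-[(6S)-6-{[tert-butyl(dimethyl)silyl]oxy}heptyl]-1,3-thiazol-4-yl}-4,5-dimethoxypyridine-2-carboxylate | CCOC(=O)c1cc(OC)c(OC)c(-c2csc(CCCCC[C@H](C)O[Si](C)(C)C(C)(C)C)n2)n1 | intermediate
16 | ethyl 6-{2-[(6S)-6-hydroxyheptyl]-1,3-thiazol-4-yl}-4,5-dimethoxypyridine-2-carboxylate | CCOC(=O)c1cc(OC)c(OC)c(-c2csc(CCCCC[C@H](C)O)n2)n1 | intermediate
17 | 6-{2-[(6S)-6-hydroxyheptyl]-1,3-thiazol-4-yl}-4,5-dimethoxypyridine-2-carboxylic acid | COc1cc(C(=O)O)nc(-c2csc(CCCCC[C@H](C)O)n2)c1OC | target

**Step count**
Total: 9 steps. Longest linear sequence: 8 steps (1, 2, 3, 5, 6, 7, 8, 9), with step 4 as a one-step branch.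

**Steps most likely to fail**

Step 5. The dianion may form incompletely or be quenched by proton transfer from the more acidic product, and the tricarbonyl chain may fragment by retro-Claisen cleavage or cyclise prematurely on work-up. The fallback builds the chain in the opposite direction, sets out from 7 and comes back to the route at 12. Ester 7 would be converted with MeNH(OMe)·HCl and iPrMgCl in THF into the Weinreb amide F1. Addition of (methoxymethyl)lithium, generated from Bu3SnCH2OMe and n-BuLi at −78 °C, would give the methoxymethyl ketone F2. Soft enolisation with MgBr2·OEt2 and iPr2NEt and C-acetylation by 1-acetylbenzotriazole would give the 2-methoxy-1,3-diketone F3. Its dianion (LiN(iPr)2, 2 equiv.) would then be added to an excess of diethyl oxalate 9, which acylates the terminal methyl group and delivers 12 by the classical oxalylation of a 1,3-diketone.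

Step 6. The condensation may stall at the enaminone or at the 4-pyranone, and ammonia may attack the ester or cleave the tricarbonyl chain before the ring has closed. The fallback separates ring closure from nitrogen introduction, sets out from 12 and comes back at 14. Compound 12 would first be cyclodehydrated under weakly acidic, nucleophile-free conditions (pyridinium p-toluenesulfonate, toluene, 90 °C, molecular sieves) to the 4-pyranone F4, which is isolated. F4 would then be treated with ammonia in ethanol in a sealed vessel at 60 °C, where conjugate addition, ring opening and reclosure exchange the ring oxygen for nitrogen and give 14.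

Step 7. Methylation may take place on nitrogen (the pyridone nitrogen, or quaternisation of the thiazole) in competition with oxygen. The fallback forms the C4–O bond at the ring carbon by substitution and avoids an alkylating agent altogether; it sets out from 14 and comes back at 17. Neutral deoxychlorination of 14 with PPh3 and Cl3CCN in toluene would give the 4-chloropyridine F5. Nucleophilic aromatic substitution with NaOMe in MeOH at the position para to the ring nitrogen would introduce the methoxy group and at the same time exchange the ester, giving the methyl ester F6. Desilylation with HCl in MeOH would give the hydroxy methyl ester F7, and saponification with LiOH as in step 9 would give 17.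

**Further compounds**
F1 | step 5 | 2-[(6S)-6-{[tert-butyl(dimethyl)silyl]oxy}heptyl]-N-methoxy-N-methyl-1,3-thiazole-4-carboxamide | CON(C)C(=O)c1csc(CCCCC[C@H](C)O[Si](C)(C)C(C)(C)C)n1
F2 | step 5 | 1-{2-[(6S)-6-{[tert-butyl(dimethyl)silyl]oxy}heptyl]-1,3-thiazol-4-yl}-2-methoxyethan-1-one | COCC(=O)c1csc(CCCCC[C@H](C)O[Si](C)(C)C(C)(C)C)n1
F3 | step 5 | 1-{2-[(6S)-6-{[tert-butyl(dimethyl)silyl]oxy}heptyl]-1,3-thiazol-4-yl}-2-methoxybutane-1,3-dione | CC(=O)C(OC)C(=O)c1csc(CCCCC[C@H](C)O[Si](C)(C)C(C)(C)C)n1
F4 | step 6 | ethyl 6-{2-[(6S)-6-{[tert-butyl(dimethyl)silyl]oxy}heptyl]-1,3-thiazol-4-yl}-5-methoxy-4-oxo-4H-pyran-2-carboxylate | CCOC(=O)c1cc(=O)c(OC)c(-c2csc(CCCCC[C@H](C)O[Si](C)(C)C(C)(C)C)n2)o1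
F5 | step 7 | ethyl 6-{2-[(6S)-6-{[tert-butyl(dimethyl)silyl]oxy}heptyl]-1,3-thiazol-4-yl}-4-chloro-5-methoxypyridine-2-carboxylate | CCOC(=O)c1cc(Cl)c(OC)c(-c2csc(CCCCC[C@H](C)O[Si](C)(C)C(C)(C)C)n2)n1
F6 | step 7 | methyl 6-{2-[(6S)-6-{[tert-butyl(dimethyl)silyl]oxy}heptyl]-1,3-thiazol-4-yl}-4,5-dimethoxypyridine-2-carboxylate | COC(=O)c1cc(OC)c(OC)c(-c2csc(CCCCC[C@H](C)O[Si](C)(C)C(C)(C)C)n2)n1
F7 | step 7 | methyl 6-{2-[(6S)-6-hydroxyheptyl]-1,3-thiazol-4-yl}-4,5-dimethoxypyridine-2-carboxylate | COC(=O)c1cc(OC)c(OC)c(-c2csc(CCCCC[C@H](C)O)n2)n1
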